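**Retrosynthetic overview**
1. The hydroperoxide is installed last but one, by addition–elimination of hydroperoxide anion on a chloroquinone (vinylogous acid chloride to vinylogous peracid), with the para hydroxyl masked as a MOM ether.
2. The OH and OOH positions are differentiated by mono-hydrolysis of the symmetric 2,5-dichloro-3,6-bis(indolyl)quinone 11.
3. Key C–C bonds: two successive intermolecular Michael additions of 5-prenylindole (C3) to 2,5-dichloro-1,4-benzoquinone, each followed by DDQ re-oxidation.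
4. 5-Prenylindole comes from 5-bromoindole by N-silylation, Br/Li exchange, copper-catalysed prenylation and desilylation.
5. No ring is formed: the indole and quinone rings are bought intact.

**Assumptions**
- The target has no stereocentre and no stereogenic double bond, so it is achiral and no stereocontrol is needed.
- Salts formed by simple proton transfer (sodium indolide in step 1, quinone oxide salts in steps 6 to 8) are treated as ionised forms of the numbered compounds and are not numbered separately.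
- The final hydroperoxide installation and unmasking (steps 8 and 9) are designed by analogy with acid chloride to peracid chemistry and are the least certain part of the route.

**Route**

Step 1
Reactants: 1 5-bromo-1H-indole
Product: 2 5-bromo-1-[tri(propan-2-yl)silyl]-1H-indole
Conditions: NaH (1.2 equiv), THF, 0 °C; then TIPSCl (1.1 equiv), 0 °C to rt
Reagents that add atoms: triisopropylsilyl chloride (TIPSCl), CC(C)[Si](Cl)(C(C)C)C(C)C
Why: N-silylation of the indolide (protection) removes the acidic N–H, and the bulky TIPS group shields C2 from lithiation in the next step.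

Step 2
Reactants: 2 5-bromo-1-[tri(propan-2-yl)silyl]-1H-indole; 3 1-bromo-3-methylbut-2-ene (prenyl bromide)
Product: 5 5-(3-methylbut-2-en-1-yl)-1-[tri(propan-2-yl)silyl]-1H-indole, via aryllithium 4 (not isolated)
Conditions: t-BuLi (2.1 equiv), THF, −78 °C, 30 min; then CuBr·SMe2 (10 mol %), 3 (1.3 equiv), −78 °C to rt
Reagents that add atoms: none
Why: Bromine–lithium exchange gives the C5 aryllithium cleanly, and copper-catalysed allylic substitution at the unhindered primary carbon of prenyl bromide gives the linear prenyl arene.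

Step 3
Reactants: 5 5-(3-methylbut-2-en-1-yl)-1-[tri(propan-2-yl)silyl]-1H-indole
Product: 6 5-(3-methylbut-2-en-1-yl)-1H-indole (5-prenylindole)
Conditions: TBAF (1.2 equiv), THF, 0 °C to rt; water work-up
Reagents that add atoms: none
Why: Fluoride-mediated N–Si cleavage (desilylation) is driven by the strong Si–F bond and leaves the prenyl olefin untouched.

Step 4
Reactants: 6 5-(3-methylbut-2-en-1-yl)-1H-indole; 7 2,5-dichlorocyclohexa-2,5-diene-1,4-dione (2,5-dichloro-1,4-benzoquinone, 1.2 equiv)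
Product: 9 2,5-dichloro-3-[5-(3-methylbut-2-en-1-yl)-1H-indol-3-yl]cyclohexa-2,5-diene-1,4-dione, via hydroquinone adduct 8 (not isolated)
Conditions: AcOH/THF (1:1), rt, 16 h, dark; then DDQ (1.0 equiv), 0 °C to rt
Reagents that add atoms: none
Why: Acid-promoted intermolecular Michael addition of indole C3 to the unsubstituted β-carbon of the electron-poor quinone gives hydroquinone 8 after tautomerisation, which DDQ dehydrogenates back to the quinone; acetic acid is mild enough to spare the prenyl group.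

Step 5
Reactants: 9 2,5-dichloro-3-[5-(3-methylbut-2-en-1-yl)-1H-indol-3-yl]cyclohexa-2,5-diene-1,4-dione; 6 5-(3-methylbut-2-en-1-yl)-1H-indole (1.3 equiv)
Product: 11 2,5-dichloro-3,6-bis[5-(3-methylbut-2-en-1-yl)-1H-indol-3-yl]cyclohexa-2,5-diene-1,4-dione, via bis-indolyl hydroquinone 10 (not isolated)
Conditions: AcOH, 40 °C, 24 h; then DDQ (1.0 equiv), THF, 0 °C to rt
Reagents that add atoms: none
Why: A second Michael addition of indole C3 can only occur at the one remaining C–H position (para to the first indole), and DDQ oxidation of the hydroquinone restores the quinone.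

Step 6
Reactants: 11 2,5-dichloro-3,6-bis[5-(3-methylbut-2-en-1-yl)-1H-indol-3-yl]cyclohexa-2,5-diene-1,4-dione
Product: 12 2-chloro-5-hydroxy-3,6-bis[5-(3-methylbut-2-en-1-yl)-1H-indol-3-yl]cyclohexa-2,5-diene-1,4-dione
Conditions: NaOH (1 M aq, 2.5 equiv), THF, 0 °C to rt; then 1 M HCl
Reagents that add atoms: sodium hydroxide, [Na+].[OH-]
Why: Hydroxide displaces one chloride by addition–elimination (hydrolysis of a vinylogous acid chloride), and the resulting vinylogous carboxylate anion deactivates the ring so the reaction stops at mono-hydrolysis.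

Step 7
Reactants: 12 2-chloro-5-hydroxy-3,6-bis[5-(3-methylbut-2-en-1-yl)-1H-indol-3-yl]cyclohexa-2,5-diene-1,4-dione
Product: 13 2-chloro-5-(methoxymethoxy)-3,6-bis[5-(3-methylbut-2-en-1-yl)-1H-indol-3-yl]cyclohexa-2,5-diene-1,4-dione
Conditions: MOMCl (1.2 equiv), i-Pr2NEt (1.5 equiv), CH2Cl2, 0 °C
Reagents that add atoms: chloromethyl methyl ether (MOMCl), COCCl
Why: O-Alkylation of the acidic hydroxyquinone (pKa about 4) gives a neutral vinylogous MOM ester, which restores electrophilicity at the C–Cl carbon while the far less acidic indole N–H is untouched.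

Step 8
Reactants: 13 2-chloro-5-(methoxymethoxy)-3,6-bis[5-(3-methylbut-2-en-1-yl)-1H-indol-3-yl]cyclohexa-2,5-diene-1,4-dione
Product: 14 2-hydroperoxy-5-(methoxymethoxy)-3,6-bis[5-(3-methylbut-2-en-1-yl)-1H-indol-3-yl]cyclohexa-2,5-diene-1,4-dione
Conditions: 30% aq H2O2 (10 equiv), LiOH·H2O (2.0 equiv), THF/H2O (4:1), 0 °C, inverse addition of 13, 20 min; cold 0.5 M HCl to pH 3–4, EtOAc extraction, water washes, no reductive quench; use at once
Reagents that add atoms: hydrogen peroxide, OO
Why: Lithium hydroperoxide, an alpha-effect nucleophile, displaces the vinylic chloride by addition–elimination exactly as acid chlorides are converted to peracids, while excess H2O2 suppresses bis-quinonyl peroxide formation and the product peroxide anion resists further attack.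

Step 9
Reactants: 14 2-hydroperoxy-5-(methoxymethoxy)-3,6-bis[5-(3-methylbut-2-en-1-yl)-1H-indol-3-yl]cyclohexa-2,5-diene-1,4-dione
Product: 15 2-hydroperoxy-5-hydroxy-3,6-bis[5-(3-methylbut-2-en-1-yl)-1H-indol-3-yl]cyclohexa-2,5-diene-1,4-dione (hydroperoxycochliodinol)
Conditions: AcOH/THF/H2O (3:1:1), rt, dark; cold work-up, reversed-phase or Sephadex LH-20 purification
Reagents that add atoms: none
Why: Mild acid hydrolysis of the MOM acetal proceeds through the methoxymethyl oxocarbenium ion because the hydroxyquinone is a good leaving group, under conditions that hydroperoxides, indoles and prenyl groups tolerate.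

**Compound list**
1 | 5-bromo-1H-indole | Brc1ccc2[nH]ccc2c1 | starting material
2 | 5-bromo-1-[tri(propan-2-yl)silyl]-1H-indole | CC(C)[Si](C(C)C)(C(C)C)n1ccc2cc(Br)ccc21 | intermediate
3 | 1-bromo-3-methylbut-2-ene (prenyl bromide) | CC(C)=CCBr | starting material
4 | 5-lithio-1-[tri(propan-2-yl)silyl]-1H-indole | CC(C)[Si](C(C)C)(C(C)C)n1ccc2cc([Li])ccc21 | intermediate
5 | 5-(3-methylbut-2-en-1-yl)-1-[tri(propan-2-yl)silyl]-1H-indole | CC(C)=CCc1ccc2c(ccn2[Si](C(C)C)(C(C)C)C(C)C)c1 | intermediate
6 | 5-(3-methylbut-2-en-1-yl)-1H-indole | CC(C)=CCc1ccc2[nH]ccc2c1 | intermediate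
7 | 2,5-dichlorocyclohexa-2,5-diene-1,4-dione | O=C1C=C(Cl)C(=O)C=C1Cl | starting material
8 | 2,5-dichloro-3-[5-(3-methylbut-2-en-1-yl)-1H-indol-3-yl]benzene-1,4-diol | Oc1cc(Cl)c(O)c(-c2c[nH]c3ccc(CC=C(C)C)cc23)c1Cl | intermediate
9 | 2,5-dichloro-3-[5-(3-methylbut-2-en-1-yl)-1H-indol-3-yl]cyclohexa-2,5-diene-1,4-dione | O=C1C=C(Cl)C(=O)C(c2c[nH]c3ccc(CC=C(C)C)cc23)=C1Cl | intermediate
10 | 2,5-dichloro-3,6-bis[5-(3-methylbut-2-en-1-yl)-1H-indol-3-yl]benzene-1,4-diol | Oc1c(Cl)c(-c2c[nH]c3ccc(CC=C(C)C)cc23)c(O)c(Cl)c1-c1c[nH]c2ccc(CC=C(C)C)cc12 | intermediate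
11 | 2,5-dichloro-3,6-bis[5-(3-methylbut-2-en-1-yl)-1H-indol-3-yl]cyclohexa-2,5-diene-1,4-dione | O=C1C(Cl)=C(c2c[nH]c3ccc(CC=C(C)C)cc23)C(=O)C(Cl)=C1c1c[nH]c2ccc(CC=C(C)C)cc12 | intermediate
12 | 2-chloro-5-hydroxy-3,6-bis[5-(3-methylbut-2-en-1-yl)-1H-indol-3-yl]cyclohexa-2,5-diene-1,4-dione | O=C1C(Cl)=C(c2c[nH]c3ccc(CC=C(C)C)cc23)C(=O)C(O)=C1c1c[nH]c2ccc(CC=C(C)C)cc12 | intermediate
13 | 2-chloro-5-(methoxymethoxy)-3,6-bis[5-(3-methylbut-2-en-1-yl)-1H-indol-3-yl]cyclohexa-2,5-diene-1,4-dione | O=C1C(Cl)=C(c2c[nH]c3ccc(CC=C(C)C)cc23)C(=O)C(OCOC)=C1c1c[nH]c2ccc(CC=C(C)C)cc12 | intermediate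
14 | 2-hydroperoxy-5-(methoxymethoxy)-3,6-bis[5-(3-methylbut-2-en-1-yl)-1H-indol-3-yl]cyclohexa-2,5-diene-1,4-dione | O=C1C(OO)=C(c2c[nH]c3ccc(CC=C(C)C)cc23)C(=O)C(OCOC)=C1c1c[nH]c2ccc(CC=C(C)C)cc12 | intermediate
15 | 2-hydroperoxy-5-hydroxy-3,6-bis[5-(3-methylbut-2-en-1-yl)-1H-indol-3-yl]cyclohexa-2,5-diene-1,4-dione (hydroperoxycochliodinol) | CC(C)=CCc1ccc2[nH]cc(C3=C(O)C(=O)C(c4c[nH]c5ccc(CC=C(C)C)cc45)=C(OO)C3=O)c2c1 | target

**Step count and risks**
Total steps: 9. Longest linear sequence: 9 steps (1 to 15); compound 6 is used in both step 4 and step 5.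

The three steps most likely to fail:

Step 8 (hydroperoxide displacement of chloride; risks are quinone epoxidation, attack at the MOM-bearing carbon, peroxide dimer formation and decomposition of the peroxide anion). The fallback sets out from 13 and comes back at 15. Free hydrogen peroxide is replaced by a mono-protected peroxide nucleophile. Ozonolysis of 2,3-dimethylbut-2-ene in MeOH/CH2Cl2 at −78 °C gives 2-methoxypropan-2-yl hydroperoxide F2. Its caesium salt (1.1 equiv, Cs2CO3, DMF, 0 °C) displaces the chloride of 13 to give 2-(methoxymethoxy)-5-[(2-methoxypropan-2-yl)peroxy]-3,6-bis[5-(3-methylbut-2-en-1-yl)-1H-indol-3-yl]cyclohexa-2,5-diene-1,4-dione F3. F3 is a neutral peroxyketal, so no peroxide anion or excess H2O2 is present. AcOH/THF/H2O at rt then cleaves the peroxyketal and the MOM acetal together to give 15.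

Step 9 (acidic MOM removal next to a vinylogous peracid). The fallback sets out from 12 and comes back at 15. The acid-labile mask is replaced by a fluoride-labile one. Compound 12 with SEMCl and i-Pr2NEt in CH2Cl2 gives 2-chloro-5-{[2-(trimethylsilyl)ethoxy]methoxy}-3,6-bis[5-(3-methylbut-2-en-1-yl)-1H-indol-3-yl]cyclohexa-2,5-diene-1,4-dione F4. LiOH/H2O2 as in step 8 gives 2-hydroperoxy-5-{[2-(trimethylsilyl)ethoxy]methoxy}-3,6-bis[5-(3-methylbut-2-en-1-yl)-1H-indol-3-yl]cyclohexa-2,5-diene-1,4-dione F5. TBAF buffered with AcOH (THF, 0 °C) then induces fluoride-triggered fragmentation of the SEM group under near-neutral conditions to give 15.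

Step 5 (second Michael addition to a hindered, less electrophilic indolylquinone with an acid-sensitive prenylindole). The fallback sets out from 6 and comes back at 11. Two equivalents of 6 are combined with tetrachloro-1,4-benzoquinone (chloranil) and Cs2CO3 in MeCN at rt, a base-mediated conjugate addition–elimination needing no acid and no oxidant. The first substitution gives 2,3,5-trichloro-6-[5-(3-methylbut-2-en-1-yl)-1H-indol-3-yl]cyclohexa-2,5-diene-1,4-dione F1 (not isolated). The second indole then displaces the chloride para to the first, because the carbonyl conjugated to the first indole is deactivated. This gives 11 after chromatographic removal of the minor 2,6-bis(indolyl) isomer.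

**Further compounds**
F1 | step 5 | 2,3,5-trichloro-6-[5-(3-methylbut-2-en-1-yl)-1H-indol-3-yl]cyclohexa-2,5-diene-1,4-dione | O=C1C(Cl)=C(Cl)C(=O)C(c2c[nH]c3ccc(CC=C(C)C)cc23)=C1Cl
F2 | step 8 | 2-methoxypropan-2-yl hydroperoxide | COC(C)(C)OO
F3 | step 8 | 2-(methoxymethoxy)-5-[(2-methoxypropan-2-yl)peroxy]-3,6-bis[5-(3-methylbut-2-en-1-yl)-1H-indol-3-yl]cyclohexa-2,5-diene-1,4-dione | O=C1C(OOC(C)(C)OC)=C(c2c[nH]c3ccc(CC=C(C)C)cc23)C(=O)C(OCOC)=C1c1c[nH]c2ccc(CC=C(C)C)cc12
F4 | step 9 | 2-chloro-5-{[2-(trimethylsilyl)ethoxy]methoxy}-3,6-bis[5-(3-methylbut-2-en-1-yl)-1H-indol-3-yl]cyclohexa-2,5-diene-1,4-dione | O=C1C(Cl)=C(c2c[nH]c3ccc(CC=C(C)C)cc23)C(=O)C(OCOCC[Si](C)(C)C)=C1c1c[nH]c2ccc(CC=C(C)C)cc12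
F5 | step 9 | 2-hydroperoxy-5-{[2-(trimethylsilyl)ethoxy]methoxy}-3,6-bis[5-(3-methylbut-2-en-1-yl)-1H-indol-3-yl]cyclohexa-2,5-diene-1,4-dione | O=C1C(OO)=C(c2c[nH]c3ccc(CC=C(C)C)cc23)C(=O)C(OCOCC[Si](C)(C)C)=C1c1c[nH]c2ccc(CC=C(C)C)cc12
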